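Ring B is a six-membered carbocycle whose contiguous stereocentres C8 (CHMe), C9 (quaternary) and C10 (ring-fusion CH; drimane numbering) flank the bonds C8–C9 and C5–C10: a Diels–Alder retron once the C5=C6 alkene is shifted to C6=C7. Everything rests on cutting these two bonds back to an acyclic (2E,8Z,10E)-trienal. Its enantioselective intramolecular Diels–Alder reaction under a chiral oxazaborolidinium Lewis acid closes rings A and B at once and sets C8, C9 and C10 from alkene geometry. The diene's C6 silyloxy group makes the cycloaddition polarity-matched and is later traded for the C5=C6 alkene; arylation at C11, formylation, deprotection and sulfation follow.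

Key step: step 7

Remark 1: terpenoid carbons carry drimane numbers (ring A: C1–C5 and C10; ring B: C5–C10; gem-dimethyl on C4; C11 = benzylic carbon on C9); aryl carbons run from C1′ (bearing C11) to C6′; MOM = methoxymethyl, TIPS = triisopropylsilyl.
Remark 2: the target is taken as the free aryl hydrogen sulfate that is drawn, so the last step ends with exchange of the counter-cation for H+.

Step 1
Reactants: 1 5-bromopent-1-ene; 2 4-methylpent-3-en-2-one (mesityl oxide)
Product: 4 4,4-dimethylnon-8-en-2-one, via Grignard reagent 3 (not isolated)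
Conditions: Mg, THF, reflux; then CuBr·SMe2 (5 mol%), 2, THF, −30 to 0 °C; 1 M HCl
Reagents that add atoms: none
Why: Copper-catalysed conjugate addition of a Grignard reagent to a β,β-disubstituted enone should build the quaternary C4 with its gem-dimethyl group; no stereocentre is formed.

Step 2
Reactants: 4 4,4-dimethylnon-8-en-2-one; 5 ethyl 2-methylprop-2-enoate (ethyl methacrylate)
Product: 6 ethyl (2E)-2,7,7-trimethyl-9-oxodec-2-enoate
Conditions: second-generation Grubbs catalyst RuCl2(=CHPh)(PCy3)(H2IMes) (5 mol%), 5 (10 equiv), CH2Cl2, 40 °C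
Reagents that add atoms: none
Why: Olefin cross-metathesis of the unhindered terminal alkene with a methacrylate should give the trisubstituted enoate with (E) geometry under thermodynamic control, the ketone being inert.

Step 3
Reactants: 6 ethyl (2E)-2,7,7-trimethyl-9-oxodec-2-enoate; 7 acetaldehyde
Product: 10 ethyl (2E,10E)-2,7,7-trimethyl-9-oxododeca-2,10-dienoate, via β-hydroxy ketone 8 (not isolated), via mesylate 9 (not isolated)
Conditions: LiN(i-Pr)2, THF, −78 °C; 7; AcOH; crude aldol: MsCl, Et3N, CH2Cl2, 0 to 20 °C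
Reagents that add atoms: none
Why: Kinetic deprotonation takes the methyl rather than the neopentylic CH2 of the ketone, and the directed aldol addition followed by mesylation and E1cB elimination (aldol condensation) should give the (E)-propenyl ketone.

Step 4
Reactants: 10 ethyl (2E,10E)-2,7,7-trimethyl-9-oxododeca-2,10-dienoate
Product: 12 ethyl (2E,8Z,10E)-2,7,7-trimethyl-9-[(triisopropylsilyl)oxy]dodeca-2,8,10-trienoate, via lithium enolate 11 (not isolated)
Conditions: LiN(i-Pr)2, THF–DMPU, −78 °C; i-Pr3SiOTf, −78 to −40 °C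
Reagents that add atoms: triisopropylsilyl trifluoromethanesulfonate, CC(C)[Si](OS(=O)(=O)C(F)(F)F)(C(C)C)C(C)C
Why: Kinetic α′-deprotonation of the enone (cross-conjugated enolate, as with hindered cyclohexenones) and O-silylation should give the 2-silyloxydiene; the (Z)-enolate is expected because the bulky C4 group avoids the conjugated propenyl group.

Step 5
Reactants: 12 ethyl (2E,8Z,10E)-2,7,7-trimethyl-9-[(triisopropylsilyl)oxy]dodeca-2,8,10-trienoate
Product: 13 (2E,8Z,10E)-2,7,7-trimethyl-9-[(triisopropylsilyl)oxy]dodeca-2,8,10-trien-1-ol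
Conditions: i-Bu2AlH (2.2 equiv), CH2Cl2, −78 °C; aq. Rochelle salt
Reagents that add atoms: none
Why: Hydride reduction of the enoate to the allylic alcohol should leave the bulky silyl dienol ether untouched.

Step 6
Reactants: 13 (2E,8Z,10E)-2,7,7-trimethyl-9-[(triisopropylsilyl)oxy]dodeca-2,8,10-trien-1-ol
Product: 14 (2E,8Z,10E)-2,7,7-trimethyl-9-[(triisopropylsilyl)oxy]dodeca-2,8,10-trienal
Conditions: MnO2 (activated, excess), CH2Cl2, 20 °C; used at once
Reagents that add atoms: none
Why: Neutral MnO2 oxidation of the allylic alcohol should give the (E)-enal without harming the acid-sensitive silyloxydiene or triggering thermal cyclisation.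

Step 7
Reactants: 14 (2E,8Z,10E)-2,7,7-trimethyl-9-[(triisopropylsilyl)oxy]dodeca-2,8,10-trienal
Product: 15 (1R,2R,4aS,8aR)-1,2,5,5-tetramethyl-4-[(triisopropylsilyl)oxy]-1,2,4a,5,6,7,8,8a-octahydronaphthalene-1-carbaldehyde (trans-fused; 5S,8R,9R,10R in drimane numbering)
Conditions: (S)-oxazaborolidinium triflimide [from (S)-α,α-diphenylprolinol, (o-TolBO)3 and Tf2NH] (20 mol%), CH2Cl2 (0.02 M), −78 to −40 °C
Reagents that add atoms: none
Why: The protonated oxazaborolidine binds the formyl group (B–O bond plus formyl C–H···O contact) and lowers the LUMO of the (E)-2-methylenal, which then undergoes a concerted, asynchronous [4+2] cycloaddition with the tethered silyloxydiene, C5–C10 bonding (nucleophilic diene terminus to the β-carbon) running ahead of C8–C9. The closest known reaction type is the chiral boron Lewis acid-catalysed intramolecular Diels–Alder reaction of (2E,7E,9E)-2-methyltrienals to trans-fused bicycles. Ring A closes in fused mode through the four-carbon C1–C4 tether (C5–C10 bond), and ring B is the cyclohexene of the cycloaddition itself, completed by the C8–C9 bond. C9 and C10 follow from the (E)-enal geometry (9-Me cis to C1), C8 from the (E)-propenyl terminus in the formyl-endo transition state (8-Me cis to CHO, trans to 9-Me), C5 from the (Z)-enol ether with the tether anti (trans ring fusion), and the absolute sense from the (S)-catalyst, whose aryl group should shield the si face of the enal α-carbon so that C8 adds to its re face. The step needs endo over exo selectivity and enantioface control: low-temperature Lewis acid activation favours the formyl-endo, tether-anti arrangement, while the tether and the polarity-matched C6 silyloxy group fix the regiochemistry.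

Step 8
Reactants: 16 benzene-1,2,4-triol
Product: 17 1,2,4-tris(methoxymethoxy)benzene
Conditions: MOMCl (3.5 equiv), i-Pr2NEt, CH2Cl2, 0 to 20 °C, argon
Reagents that add atoms: chloromethyl methyl ether, COCCl
Why: O-Alkylation of the three phenols (Williamson-type acetal protection) should give ethers that survive organolithium and dissolving-metal steps and direct ortho-lithiation later.

Step 9
Reactants: 17 1,2,4-tris(methoxymethoxy)benzene
Product: 18 1-bromo-2,4,5-tris(methoxymethoxy)benzene
Conditions: NBS, MeCN, 0 °C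
Reagents that add atoms: N-bromosuccinimide, O=C1CCC(=O)N1Br
Why: Electrophilic aromatic bromination should go to the one position that is para to one ether oxygen, ortho to another and unhindered.

Step 10
Reactants: 18 1-bromo-2,4,5-tris(methoxymethoxy)benzene; 15 the cycloadduct aldehyde
Product: 21 (1R,2R,4aS,8aR)-1,2,5,5-tetramethyl-1-[2,4,5-tris(methoxymethoxy)benzyl]-4-[(triisopropylsilyl)oxy]-1,2,4a,5,6,7,8,8a-octahydronaphthalene, via aryllithium 19 (not isolated), via lithium alkoxide 20 (not isolated)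
Conditions: n-BuLi, THF, −78 °C; 15, −78 to −30 °C; then transferred into Li, NH3(l)–THF, −78 °C; NH4Cl
Reagents that add atoms: none
Why: Bromine–lithium exchange and 1,2-addition to the non-enolisable neopentyl aldehyde give a benzylic alkoxide (C11 epimers), whose C–O bond is cleaved by dissolving-metal reduction on NH4Cl addition, so no benzylic cation next to C9 arises and the transient C11 stereocentre is erased.

Step 11
Reactants: 21 the silyl enol ether
Product: 23 (1S,3R,4R,4aR,8aS)-3,4,8,8-tetramethyl-4-[2,4,5-tris(methoxymethoxy)benzyl]decahydronaphthalen-1-ol (6-OH axial, anti to H-5), via ketone 22 (not isolated)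
Conditions: Bu4NF, AcOH, THF, 0 °C; then NaBH4, MeOH, −20 to 0 °C
Reagents that add atoms: none
Why: Buffered fluoride desilylation gives the C6 ketone, and borohydride should attack it equatorially because the axial path is blocked by the syn-axial methyl groups on C4 and C8, which sets the axial C6 alcohol.

Step 12
Reactants: 23 the axial C6 alcohol
Product: 24 (1R,2R,8aS)-1,2,5,5-tetramethyl-1-[2,4,5-tris(methoxymethoxy)benzyl]-1,2,3,5,6,7,8,8a-octahydronaphthalene (C5=C6 alkene)
Conditions: POCl3, pyridine, 0 to 60 °C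
Reagents that add atoms: none
Why: E2 dehydration through the dichlorophosphate should take the anti-periplanar axial H-5 in preference to H-7 (Saytzeff orientation, relief of 1,3-diaxial strain) and give the trisubstituted C5=C6 alkene, as axial 6-hydroxy steroids give 5-enes.

Step 13
Reactants: 24 the C5=C6 alkene
Product: 26 2,3,6-tris(methoxymethoxy)-5-{[(1R,2R,8aS)-1,2,5,5-tetramethyl-1,2,3,5,6,7,8,8a-octahydronaphthalen-1-yl]methyl}benzaldehyde, via aryllithium 25 (not isolated)
Conditions: n-BuLi, TMEDA, THF, −78 to 0 °C; DMF, −78 to 20 °C; H2O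
Reagents that add atoms: N,N-dimethylformamide, CN(C)C=O
Why: Directed ortho-metalation should occur at C3′, the only position flanked by two MOM ethers, and formylation of the aryllithium places the aldehyde there.

Step 14
Reactants: 26 the tris-MOM aldehyde
Product: 27 2,3,6-trihydroxy-5-{[(1R,2R,8aS)-1,2,5,5-tetramethyl-1,2,3,5,6,7,8,8a-octahydronaphthalen-1-yl]methyl}benzaldehyde
Conditions: HCl (3 M aq.), MeOH–THF, 40 °C, argon
Reagents that add atoms: none
Why: Acid-catalysed acetal cleavage frees the three phenols under conditions too mild to protonate the hindered trisubstituted alkene.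

Step 15
Reactants: 27 the triol aldehyde
Product: 29 2-formyl-3,4-dihydroxy-6-{[(1R,2R,8aS)-1,2,5,5-tetramethyl-1,2,3,5,6,7,8,8a-octahydronaphthalen-1-yl]methyl}phenyl hydrogen sulfate (target), via cyclic phenylboronate 28 (not isolated)
Conditions: PhB(OH)2, 4 Å molecular sieves, pyridine, 20 °C; SO3·pyridine, 40 °C; H2O; sulfonic acid resin (H+ form), 0 °C
Reagents that add atoms: sulfur trioxide–pyridine complex, [O-]S(=O)(=O)[n+]1ccccc1
Why: The 4′,5′-catechol is masked in situ as its five-membered phenylboronate, so O-sulfation with SO3·pyridine can only take the remaining C2′ phenol; water then hydrolyses the boronate and cation exchange gives the acid form.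

Compound list
1 | 5-bromopent-1-ene | C=CCCCBr | starting material
2 | 4-methylpent-3-en-2-one (mesityl oxide) | CC(=O)C=C(C)C | starting material
3 | pent-4-en-1-ylmagnesium bromide | C=CCCC[Mg]Br | intermediate
4 | 4,4-dimethylnon-8-en-2-one | CC(=O)CC(C)(C)CCCC=C | intermediate
5 | ethyl 2-methylprop-2-enoate | CCOC(=O)C(C)=C | starting material
6 | ethyl (2E)-2,7,7-trimethyl-9-oxodec-2-enoate | CCOC(=O)/C(C)=C/CCCC(C)(C)CC(C)=O | intermediate
7 | acetaldehyde | CC=O | starting material
8 | ethyl (2E)-11-hydroxy-2,7,7-trimethyl-9-oxododec-2-enoate (C11 epimers) | CCOC(=O)/C(C)=C/CCCC(C)(C)CC(=O)CC(C)O | intermediate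
9 | ethyl (2E)-2,7,7-trimethyl-11-(methylsulfonyloxy)-9-oxododec-2-enoate | CCOC(=O)/C(C)=C/CCCC(C)(C)CC(=O)CC(C)OS(C)(=O)=O | intermediate
10 | ethyl (2E,10E)-2,7,7-trimethyl-9-oxododeca-2,10-dienoate | CCOC(=O)/C(C)=C/CCCC(C)(C)CC(=O)/C=C/C | intermediate
11 | lithium (2E,8Z,10E)-1-ethoxy-2,7,7-trimethyl-1-oxododeca-2,8,10-trien-9-olate | [Li+].CCOC(=O)/C(C)=C/CCCC(C)(C)/C=C([O-])/C=C/C | intermediate
12 | ethyl (2E,8Z,10E)-2,7,7-trimethyl-9-[(triisopropylsilyl)oxy]dodeca-2,8,10-trienoate | CCOC(=O)/C(C)=C/CCCC(C)(C)/C=C(O[Si](C(C)C)(C(C)C)C(C)C)/C=C/C | intermediate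
13 | (2E,8Z,10E)-2,7,7-trimethyl-9-[(triisopropylsilyl)oxy]dodeca-2,8,10-trien-1-ol | OC/C(C)=C/CCCC(C)(C)/C=C(O[Si](C(C)C)(C(C)C)C(C)C)/C=C/C | intermediate
14 | (2E,8Z,10E)-2,7,7-trimethyl-9-[(triisopropylsilyl)oxy]dodeca-2,8,10-trienal | O=C/C(C)=C/CCCC(C)(C)/C=C(O[Si](C(C)C)(C(C)C)C(C)C)/C=C/C | intermediate
15 | (1R,2R,4aS,8aR)-1,2,5,5-tetramethyl-4-[(triisopropylsilyl)oxy]-1,2,4a,5,6,7,8,8a-octahydronaphthalene-1-carbaldehyde | O=C[C@]1(C)[C@H](C)C=C(O[Si](C(C)C)(C(C)C)C(C)C)[C@@H]2C(C)(C)CCC[C@@H]12 | intermediate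
16 | benzene-1,2,4-triol | Oc1ccc(O)c(O)c1 | starting material
17 | 1,2,4-tris(methoxymethoxy)benzene | COCOc1ccc(OCOC)c(OCOC)c1 | intermediate
18 | 1-bromo-2,4,5-tris(methoxymethoxy)benzene | COCOc1cc(OCOC)c(OCOC)cc1Br | intermediate
19 | [2,4,5-tris(methoxymethoxy)phenyl]lithium | [Li]c1cc(OCOC)c(OCOC)cc1OCOC | intermediate
20 | lithium alkoxide of the C11 benzylic carbinol from 15 and 19 (C11 epimers) | [Li+].[O-]C([C@]1(C)[C@H](C)C=C(O[Si](C(C)C)(C(C)C)C(C)C)[C@@H]2C(C)(C)CCC[C@@H]12)c1cc(OCOC)c(OCOC)cc1OCOC | intermediate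
21 | (1R,2R,4aS,8aR)-1,2,5,5-tetramethyl-1-[2,4,5-tris(methoxymethoxy)benzyl]-4-[(triisopropylsilyl)oxy]-1,2,4a,5,6,7,8,8a-octahydronaphthalene | C([C@]1(C)[C@H](C)C=C(O[Si](C(C)C)(C(C)C)C(C)C)[C@@H]2C(C)(C)CCC[C@@H]12)c1cc(OCOC)c(OCOC)cc1OCOC | intermediate
22 | (3R,4R,4aR,8aS)-3,4,8,8-tetramethyl-4-[2,4,5-tris(methoxymethoxy)benzyl]octahydronaphthalen-1(2H)-one | C([C@]1(C)[C@H](C)CC(=O)[C@@H]2C(C)(C)CCC[C@@H]12)c1cc(OCOC)c(OCOC)cc1OCOC | intermediate
23 | (1S,3R,4R,4aR,8aS)-3,4,8,8-tetramethyl-4-[2,4,5-tris(methoxymethoxy)benzyl]decahydronaphthalen-1-ol | C([C@]1(C)[C@H](C)C[C@H](O)[C@@H]2C(C)(C)CCC[C@@H]12)c1cc(OCOC)c(OCOC)cc1OCOC | intermediate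
24 | (1R,2R,8aS)-1,2,5,5-tetramethyl-1-[2,4,5-tris(methoxymethoxy)benzyl]-1,2,3,5,6,7,8,8a-octahydronaphthalene | C([C@]1(C)[C@H](C)CC=C2C(C)(C)CCC[C@@H]12)c1cc(OCOC)c(OCOC)cc1OCOC | intermediate
25 | 3′-lithio derivative of 24 | C([C@]1(C)[C@H](C)CC=C2C(C)(C)CCC[C@@H]12)c1cc(OCOC)c(OCOC)c([Li])c1OCOC | intermediate
26 | 2,3,6-tris(methoxymethoxy)-5-{[(1R,2R,8aS)-1,2,5,5-tetramethyl-1,2,3,5,6,7,8,8a-octahydronaphthalen-1-yl]methyl}benzaldehyde | C([C@]1(C)[C@H](C)CC=C2C(C)(C)CCC[C@@H]12)c1cc(OCOC)c(OCOC)c(C=O)c1OCOC | intermediate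
27 | 2,3,6-trihydroxy-5-{[(1R,2R,8aS)-1,2,5,5-tetramethyl-1,2,3,5,6,7,8,8a-octahydronaphthalen-1-yl]methyl}benzaldehyde | C([C@]1(C)[C@H](C)CC=C2C(C)(C)CCC[C@@H]12)c1cc(O)c(O)c(C=O)c1O | intermediate
28 | cyclic phenylboronate of the 4′,5′-catechol of 27 | C([C@]1(C)[C@H](C)CC=C2C(C)(C)CCC[C@@H]12)c1cc3OB(c4ccccc4)Oc3c(C=O)c1O | intermediate
29 | 2-formyl-3,4-dihydroxy-6-{[(1R,2R,8aS)-1,2,5,5-tetramethyl-1,2,3,5,6,7,8,8a-octahydronaphthalen-1-yl]methyl}phenyl hydrogen sulfate | C[C@@H]1CC=C2[C@@H](CCCC2(C)C)[C@]1(C)Cc1cc(O)c(O)c(C=O)c1OS(=O)(=O)O | target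

Total step count: 15. Longest linear sequence: 13 steps (steps 1–7 and 10–15; steps 8 and 9 make the aryl fragment).

Steps most likely to fail

Step 7. The cycloaddition may proceed with insufficient endo or enantioface selectivity, or the silyl dienol ether may be degraded by the acidic catalyst before it cyclises. The fallback gives up catalytic enantiocontrol for resolution: it sets out from 14 and returns at 15. Me2AlCl (1.1 equiv, CH2Cl2, −78 to −30 °C) should give the same formyl-endo, trans-fused adduct as a racemate, that is 15 together with its mirror image ent-15 F1. Preparative chromatography on a chiral stationary phase (amylose tris(3,5-dimethylphenylcarbamate)) then supplies 15 for step 10.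

Step 12. Elimination may run toward C7 instead of C5, or the strained axial dichlorophosphate may ionise and rearrange. The fallback replaces the E2 dehydration by a carbene 1,2-hydrogen shift: it sets out from 21 and returns at 24. Desilylation of 21 (Bu4NF, AcOH) with isolation of ketone 22 and condensation with TsNHNH2 (MeOH, 50 °C) give the tosylhydrazone F2. Its aprotic Bamford–Stevens decomposition (NaOMe, diglyme, 150 °C) should deliver 24, because the carbene at C6 takes the tertiary H-5 in preference.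

Step 15. The boronate mask may be incomplete or labile so that a catechol oxygen is sulfated, or the hindered, hydrogen-bonded C2′ phenol may react too slowly. The fallback uses an isolable catechol protecting group: it sets out from 27 and returns at 29. t-Bu2Si(OTf)2 and 2,6-lutidine (CH2Cl2, 0 °C) bridge only the 1,2-diol and give the cyclic di-tert-butylsilylene phenol F3. SO3·pyridine (pyridine, 50 °C) then gives the silylene-protected aryl hydrogen sulfate F4, and HF·pyridine (THF, 0 °C) followed by cation exchange releases 29.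

Further compounds
F1 | step 7 | ent-15, (1S,2S,4aR,8aS)-1,2,5,5-tetramethyl-4-[(triisopropylsilyl)oxy]-1,2,4a,5,6,7,8,8a-octahydronaphthalene-1-carbaldehyde | O=C[C@@]1(C)[C@@H](C)C=C(O[Si](C(C)C)(C(C)C)C(C)C)[C@H]2C(C)(C)CCC[C@H]12
F2 | step 12 | 4-methylbenzenesulfonylhydrazone of ketone 22 | C([C@]1(C)[C@H](C)CC(=NNS(=O)(=O)c3ccc(C)cc3)[C@@H]2C(C)(C)CCC[C@@H]12)c1cc(OCOC)c(OCOC)cc1OCOC
F3 | step 15 | 4′,5′-O-(di-tert-butylsilylene) derivative of 27 | C([C@]1(C)[C@H](C)CC=C2C(C)(C)CCC[C@@H]12)c1cc3O[Si](C(C)(C)C)(C(C)(C)C)Oc3c(C=O)c1O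
F4 | step 15 | 2′-O-hydrogen sulfate of F3 | C([C@]1(C)[C@H](C)CC=C2C(C)(C)CCC[C@@H]12)c1cc3O[Si](C(C)(C)C)(C(C)(C)C)Oc3c(C=O)c1OS(=O)(=O)O
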